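## The problem

Compound 29 is a germacranolide: a ten-membered carbocycle (C1–C10) to which a γ-lactone (O6, C12, C11, C7, C6) is trans-fused across C6–C7. A synthesis therefore has to close a medium ring at one carbon–carbon bond while four ring carbons already carry oxygen. There are seven stereocentres: the cis-4,5-epoxide (C4 R, C5 S), C6 (S), C7 (R), C8 (S), C11 (R) and the tertiary acetate carbon C10 (R). Six of them form a chain of induction: the epoxide can be set by a reagent and then steers C6, C6 steers C7 and C7 steers C11 across the five-membered ring, and O6 can steer C8 through a chelate. C10 is cut off from all of them by the C9 methylene and has no reliable controller. Several groups are fragile: the trisubstituted epoxide (acids), the 13-acetoxymethyl lactone (loses acetic acid with base), the tiglate (ozone, one-electron reductants, enolates), a free O8 next to the lactone (acyl migration from O6 to O8), and a C8 ketone next to the lactone (β-elimination of O6). The feature that the plan uses is that the lactone bond C7–C11 lies next to the C6–O bond in a five-membered ring while the neighbouring C8 bears oxygen: a two-carbon haloacetal on O6 can give a C11 radical that closes 5-exo onto C7 of a C7=C8 olefin and leaves a C8 radical for an oxygen trap.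

## Retrosynthesis

**Ester bonds at O10 and O8.** Cutting the O10–acetyl bond of 29 gives tertiary alcohol 28, cutting the O8–tigloyl bond gives diol 27, and 27 comes from silyl ether 26. The tiglate is put on late because it would not survive ozonolysis, SmI2 or enolate chemistry. It goes on before the tertiary acetate because a tertiary acetate beside a free syn-1,3 hydroxyl could migrate. The forward steps must acylate a hindered secondary and then a tertiary hydroxyl without eliminating acetic acid across C11–C13.

**C1 carbonyl and the C1–C10 ring bond.** The α-ketol of 26 is the oxidation product of 1,10-diol 25, and cutting C1–C10 in 25 gives keto aldehyde 24. This is the one ring bond whose cleavage leaves two carbonyl groups that are both latent olefins of simple terpene chains. Cuts at C2–C3 or C9–C10 would need carbanions beside the epoxide or the lactone. The precursor is open-chain apart from the lactone. The forward reaction, a SmI2 pinacol closure, must spare epoxide, lactone and acetate, and it alone decides C10; this is the weakest link of the plan.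

**Carbonyls from olefins, and C13.** Both carbonyls of 24 come from olefins of diene 22 by ozonolysis (C1 from the isopropylidene end, C10 from the methallyl end). The C13 acetate is cut to alcohol 21, and the C11–C13 bond to lactone 19 and formaldehyde. Making this bond on the five-membered ring lets the C7 side chain direct C11. Bringing C13 in earlier would change the radical of the key step. The forward aldol needs an enolate with no competing electrophile nearby, so O8 is silylated and no tiglate is present.

**Lactone oxidation level and the C8 configuration.** Lactone 19 goes back to lactol 18 and ethyl acetal 17, and 17 to alcohol 16. The C8 centre of 16 is cut back to ketone 15, and 15 to the epimeric alcohols 14 and aminoxyl ether 13. The order matters. With the lactone in place a C8 ketone would be a β-acyloxy ketone, and a C8 alkoxide would invite lactone migration. At the acetal stage O6 is an ether oxygen that can hold zinc in a chelate and direct hydride to the face that gives the 6,8-syn alcohol. The forward steps need an N–O cleavage and an oxidation that tolerate the epoxide and keep the C10 olefin out of conjugation.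

**C7–C11 and C8–O (key disconnection).** Cutting both bonds in 13 opens the tetrahydrofuran to bromoacetal 11. Unlike a conjugate addition to a butenolide, this forms the carbon–carbon bond and the C8–O bond in one operation from a plain E-olefin, with no carbonyl needed at C8. The precursor has only the stereocentres C4–C6. The forward step needs ring closure before trapping, trans selectivity at C6/C7 and an oxygen trap for a secondary radical.

**Acetal, C6–C7 and the two small fragments.** The acetal C–O bond of 11 is cut to dienol 9 and ethyl vinyl ether 10. The C6–C7 bond of 9 is cut to epoxy aldehyde 3 and an E-alkenyl metal from enyne 6, which joins the halves at the carbon that the adjacent epoxide controls. Aldehyde 3 is two steps from nerol 1 through epoxy alcohol 2; nerol supplies C1–C6, C15, the Z-olefin for the cis-epoxide and the masked C1 aldehyde. Enyne 6 is cut at C8–C9 into ethynylmagnesium bromide 4 and 3-chloro-2-methylprop-1-ene 5. The reverse polarity (vinyl nucleophile, propargylic halide) is avoided because propargylic halides tend to give allenes by SN2′ attack.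

## Roads not taken

**Alternative 1:** The ten-membered ring would be made by expanding a six-membered ring. The cut is C8–C9 (formed) against the old ring bond C1–C6 (broken). The potassium alkoxide of divinyl carbinol A1, a monoterpene-derived cyclohexenol with a 2-alkoxyvinyl group on the carbinol carbon and an isopropenyl group beside it, would undergo an anionic oxy-Cope shift (KH, 18-crown-6). The product is the C6 enolate of (Z,E)-cyclodecadienone A2, which carries O8 as a 4-methoxybenzyl ether.
- Merits: no macrocyclisation entropy, both olefin geometries fixed by the old ring and a chair transition state, and a short chiral-pool entry. On ring formation this road is clearly better than the chosen plan.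
- Weak points: A2 has one stereocentre and none of the lactone carbons. C7 alkylation, C6 reduction, C11, C13, the epoxide and the C1/C10 oxidation pattern would all have to be added to a flexible cyclodecadiene prone to transannular reactions. The enolate formed in the key step has the C8 ether in the β-position and can expel it. C8 itself depends on enol ether geometry and chair/boat selection.
- Comparison: the chosen plan sets C4–C8 and C11 on an open chain and a five-membered ring by individually understood models, and pays with a late, uncertain ring closure.

**Alternative 2:** The cut is C7–C8 and C11–C13 in one operation. The 2-lithio derivative of dithiane A4 (acyl anion for C8, carrying C9, C10 with its methyl, and C1 in an acetonide) would add to C7 of butenolide A3 anti to the C6 substituent. The lactone enolate would then be captured at C11 by formaldehyde to give trans,trans-lactone A5.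
- Merits: two ring stereocentres and C13 in one flask with a predictable outcome, and C10 arrives already set from a small chiral building block. In both respects this is better than the chosen plan, which has a separate hydroxymethylation and an uncontrolled C10.
- Weak points: C8 arrives as a masked ketone next to the lactone; unmasking gives a β-acyloxy ketone prone to elimination, and its reduction has no chelating ether oxygen. C6 carries only a CH2O stub, so C5, the cis-epoxide (by substrate control), C2–C4 and the ring closure remain. A hindered 2-substituted lithiodithiane may add 1,2.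
- Comparison: the chosen plan offers a starting material that already holds C1–C6 with the epoxide set by a reagent, and a C8–O bond formed at the acetal stage where chelation control is available.

**Alternative 3:** The ring would be formed one atom too large and contracted. Eleven-membered sulfone A6 (sulfur between C4 and C5) would be α-halogenated in situ, close to the episulfone and lose SO2 to give Z-cyclodecene A7. A7 is fused to the lactol methyl ether, with O8 silylated and the C1/C10 diol as an acetonide.
- Merits: closure of a thioether ring is far easier than any carbon–carbon closure to a ten-membered ring, the ring enforces the Z-4,5-olefin, and C10 is set before cyclisation. On ring formation and on C10 it is better than the chosen plan.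
- Weak points: the Ramberg–Bäcklund step must form a trisubstituted olefin under strongly basic conditions, which needs halogenation at a hindered α-carbon. The epoxide would be introduced afterwards by substrate control with no assurance of the required face. The acetonide must be removed with acid near that epoxide. Several steps are spent on sulfur.
- Comparison: the chosen plan fixes the epoxide first by reagent control and needs no sulfur chemistry, but accepts the riskier ring closure.

Key step: step 6

## Route

Remark: locants are those of the germacrane skeleton of 29; the acetal carbon C12 in 11–18 and C1 in 25 are epimer mixtures that later become trigonal and are left undefined in the SMILES; the CIP descriptor at C7 changes with the group on O8 although the spatial arrangement does not.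

Step 1
Reactants: 1 nerol
Product: 2 (2S,3R)-2,3-epoxynerol, ((2S,3R)-3-methyl-3-(4-methylpent-3-en-1-yl)oxiran-2-yl)methanol
Conditions: Ti(OiPr)4 (5 mol%), L-(+)-diethyl tartrate (6 mol%), tBuOOH, 4 Å MS, CH2Cl2, −20 °C
Reagents that add atoms: tert-butyl hydroperoxide, CC(C)(C)OO
Why: Sharpless asymmetric epoxidation of a Z-allylic alcohol; the L-(+)-tartrate catalyst delivers oxygen to the face of the 2,3-olefin that gives the (2S,3R)-epoxide (C4 R and C5 S of 29, cis because the olefin is Z), and the isolated 6,7-olefin, which has no directing hydroxyl, is not epoxidised.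

Step 2
Reactants: 2 (2S,3R)-2,3-epoxynerol
Product: 3 (2R,3R)-3-methyl-3-(4-methylpent-3-en-1-yl)oxirane-2-carbaldehyde
Conditions: Dess–Martin periodinane, pyridine, CH2Cl2, 0 °C
Reagents that add atoms: none
Why: Dess–Martin oxidation of a primary alcohol under pyridine buffering; the epoxide C–H is not acidic enough to epimerise and the sensitive epoxy aldehyde is used without chromatography.

Step 3
Reactants: 4 ethynylmagnesium bromide; 5 3-chloro-2-methylprop-1-ene
Product: 6 2-methylpent-1-en-4-yne
Conditions: CuCl (5 mol%), THF, 50 °C; fractional distillation
Reagents that add atoms: none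
Why: Copper-catalysed coupling of an alkynyl Grignard reagent with an allylic chloride, the classical route to skipped enynes; the methallyl unit is symmetrical, so direct and allylic substitution give the same product, and no stereocentre is formed.

Step 4
Reactants: 6 2-methylpent-1-en-4-yne; 3 (2R,3R)-epoxy aldehyde
Product: 9 (1S,2E)-5-methyl-1-[(2S,3R)-3-methyl-3-(4-methylpent-3-en-1-yl)oxiran-2-yl]hexa-2,5-dien-1-ol (4R,5S,6S), via alkenylzirconocene chloride 7 (not isolated), via alkenylmethylzinc 8 (not isolated)
Conditions: Cp2Zr(H)Cl, CH2Cl2, 20 °C; Me2Zn, toluene, −65 °C; then 3, 0 °C; NH4Cl aq.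
Reagents that add atoms: none
Why: Hydrozirconation adds Zr–H syn and anti-Markovnikov to the terminal alkyne (faster than to the 1,1-disubstituted olefin) and fixes the E geometry of C7=C8; transmetalation to zinc gives an alkenylzinc that adds 1,2 to the aldehyde. C6 is set by polar Felkin–Anh (Cornforth) control, the epoxide C–O bond lying anti to the incoming nucleophile, which gives the 5,6-anti (6S) alcohol; the cis substituent on the epoxide should reinforce this preference.

Step 5
Reactants: 9 epoxy dienol; 10 ethyl vinyl ether
Product: 11 O6-(2-bromo-1-ethoxyethyl) ether of 9 (4R,5S,6S; C12 epimers)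
Conditions: N-bromosuccinimide, ethyl vinyl ether (excess), CH2Cl2, −40 → 0 °C
Reagents that add atoms: N-bromosuccinimide, O=C1CCC(=O)N1Br
Why: Alkoxybromination of an enol ether: N-bromosuccinimide brominates the electron-rich vinyl ether far faster than the three unactivated olefins and the alcohol opens the resulting bromo-oxocarbenium ion to give the mixed bromoacetal; the new acetal centre is an inconsequential mixture.

Step 6
Reactants: 11 bromoacetal
Product: 13 2-ethoxytetrahydrofuran C8 aminoxyl ether (4R,5S,6S,7S; epimers at C8 and C12; ring O6–C12–C11–C7–C6 with the epoxide arm on C6 and trans to it on C7 the CH(O-N-tetramethylpiperidinyl)CH2C(CH3)=CH2 arm), via alkylcobaloxime 12 (not isolated)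
Conditions: Co(dmgH)2(py)Cl (1.2 equiv), NaBH4, NaOH, MeOH, 0 → 20 °C, dark; then TEMPO (5 equiv), CH2Cl2, visible light, 20 °C
Reagents that add atoms: 2,2,6,6-tetramethylpiperidin-1-oxyl (TEMPO), CC1(C)CCCC(C)(C)N1[O]
Why: Ueno–Stork haloacetal radical cyclisation in its cobaloxime-mediated, nitroxide-trapping form, a known combination for bromoacetals of allylic alcohols. Monovalent cobalt made from Co(dmgH)2(py)Cl and NaBH4 transfers an electron to the C–Br bond of 11, and the C11 radical closes the tetrahydrofuran ring (O6, C12, C11, C7, C6) by 5-exo-trig attack on C7 of the E-C7=C8 olefin. The closure follows the Beckwith–Houk chair-like transition state with the C6 epoxide arm pseudo-equatorial, which places the new C7–C8 bond trans to that arm and sets C7. The secondary C8 radical is stored by divalent cobalt as alkylcobaloxime 12; visible light then breaks the weak C–Co bond reversibly and the persistent nitroxide captures the C8 radical irreversibly as the C8–O bond. C8 forms under weak 1,2-induction from C7 and both epimers are expected, which is accepted because steps 8 and 9 rebuild C8 from the ketone. Cyclisation before trapping is secured by adding the nitroxide only after 12 has formed, and closure on C7=C8 alone is secured by distance, since the other two olefins could only be reached through eight- or nine-membered transition states. The epoxide, which is not alpha to either radical centre, and the acetal should be inert to the basic reductive medium.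

Step 7
Reactants: 13 aminoxyl ether
Product: 14 C8 alcohol of the 2-ethoxytetrahydrofuran (4R,5S,6S,7R; epimers at C8 and C12)
Conditions: Zn dust, AcOH, THF (anhydrous), 25–40 °C
Reagents that add atoms: none
Why: Reductive cleavage of the alkoxyamine N–O bond by zinc in acetic acid, the standard way to unmask nitroxide-trapped alcohols; the medium is kept anhydrous and near room temperature so that the ethyl acetal and the epoxide persist, and both C8 epimers are taken on together.

Step 8
Reactants: 14 C8 alcohol (epimers)
Product: 15 C8 ketone of the 2-ethoxytetrahydrofuran (4R,5S,6S,7S; C12 epimers)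
Conditions: Dess–Martin periodinane, pyridine, CH2Cl2, 0 °C
Reagents that add atoms: none
Why: Dess–Martin oxidation merges the C8 epimers into one ketone; the buffered neutral conditions leave the β,γ-olefin (C10=CH2) out of conjugation and do not epimerise C7, and the ketone is reduced at once.

Step 9
Reactants: 15 C8 ketone
Product: 16 (8S)-alcohol of the 2-ethoxytetrahydrofuran (4R,5S,6S,7R,8S; C12 epimers)
Conditions: Zn(BH4)2, Et2O, −30 → 0 °C; NH4Cl aq.
Reagents that add atoms: none
Why: Chelation-controlled reduction of a β-alkoxy ketone: zinc bridges the C8 carbonyl oxygen and the ring oxygen O6, the resulting bicyclic chelate exposes the C8 face turned away from C11, and hydride delivery there gives the 6,8-syn (8S) alcohol; Zn(BH4)2 leaves the epoxide and the olefins alone.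

Step 10
Reactants: 16 (8S)-alcohol
Product: 17 (8S)-tert-butyldimethylsilyl ether of 16 (4R,5S,6S,7S,8S; C12 epimers)
Conditions: tBuMe2SiCl, imidazole, DMAP (cat.), DMF, 40 °C
Reagents that add atoms: tert-butyldimethylsilyl chloride, CC(C)(C)[Si](C)(C)Cl
Why: Silylation of a secondary alcohol with a silyl chloride and imidazole; basic conditions free of Lewis acid are chosen so that neither the acetal nor the epoxide is activated, and the silyl ether blocks O8 against lactone migration and oxidation in all later steps.

Step 11
Reactants: 17 silyl ether acetal
Product: 18 lactol (2-hydroxytetrahydrofuran; 4R,5S,6S,7S,8S; C12 epimers)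
Conditions: pyridinium p-toluenesulfonate (0.2 equiv), acetone–H2O (4:1), 40 °C
Reagents that add atoms: water, O
Why: Acid-catalysed hydrolysis of a 2-alkoxytetrahydrofuran, which as a furanoside-type acetal ionises far more readily than the trisubstituted epoxide opens; the buffered pyridinium acid and moderate temperature are chosen for that margin, and the secondary silyl ether is stable to them.

Step 12
Reactants: 18 lactol
Product: 19 γ-lactone (4R,5S,6S,7S,8S)
Conditions: nPr4N[RuO4] (5 mol%), N-methylmorpholine N-oxide, 4 Å MS, CH2Cl2, 20 °C
Reagents that add atoms: none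
Why: Perruthenate-catalysed oxidation of a lactol to the γ-lactone with N-methylmorpholine N-oxide as the stoichiometric oxidant; the conditions are neutral and do not touch olefins, epoxide or silyl ether.

Step 13
Reactants: 19 γ-lactone
Product: 21 (11R)-11-hydroxymethyl lactone (4R,5S,6S,7S,8S,11R), via lithium enolate 20 (not isolated)
Conditions: LiN(iPr)2, THF, −78 °C; CH2O (gas, from cracked paraformaldehyde), −78 → −30 °C; NH4Cl aq.
Reagents that add atoms: formaldehyde, C=O
Why: Aldol-type hydroxymethylation of a lactone lithium enolate with monomeric formaldehyde; the electrophile enters trans to the C7 side chain on the five-membered enolate and sets C11 (R), which is also the thermodynamically preferred all-trans arrangement.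

Step 14
Reactants: 21 hydroxymethyl lactone
Product: 22 13-acetate (4R,5S,6S,7S,8S,11R)
Conditions: Ac2O, pyridine, DMAP (cat.), CH2Cl2, 0 °C
Reagents that add atoms: acetic anhydride, CC(=O)OC(C)=O
Why: Acetylation of a primary alcohol; it is run promptly and cold so that the β-hydroxy lactone loses neither formaldehyde (retro-aldol) nor water.

Step 15
Reactants: 22 13-acetate diene
Product: 24 keto aldehyde (C1 aldehyde and C10 methyl ketone; 4R,5S,6S,7S,8S,11R), via bis-ozonide 23 (not isolated)
Conditions: O3, CH2Cl2, −78 °C (Sudan red end-point); PPh3, −78 → 20 °C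
Reagents that add atoms: ozone, [O-][O+]=O
Why: Ozonolysis with reductive work-up cleaves the trisubstituted olefin to the C1 aldehyde and the 1,1-disubstituted olefin to the C10 methyl ketone; lactone, acetate, silyl ether and epoxide are inert to ozone at −78 °C, and the tiglate, which would not be, has not yet been introduced.

Step 16
Reactants: 24 keto aldehyde
Product: 25 ten-membered 1,10-diol (4R,5S,6S,7S,8S,10R,11R; C1 epimers)
Conditions: SmI2 (4 equiv), THF, 20 °C, slow addition of 24 to a final 0.003 M; NH4Cl aq.
Reagents that add atoms: none
Why: Intramolecular pinacol coupling of a keto aldehyde with SmI2 under high dilution: the aldehyde is reduced to its ketyl, which adds to the ketone within a samarium-bridged array and closes the ten-membered ring at C1–C10. C10 is set here by the folding of the chain, for which there is no firm model (the 8,10-syn isomer is required and C10 epimers would be separated at 26), while C1 is removed in step 17. The epoxide (not alpha to a carbonyl), the lactone and the acetate are not reduced by SmI2 in THF without additives.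

Step 17
Reactants: 25 1,10-diol
Product: 26 1-oxo-10-hydroxy macrocycle with O8 silylated (4R,5S,6S,7S,8S,10R,11R)
Conditions: IBX, DMSO, 20 °C
Reagents that add atoms: none
Why: IBX oxidation of the secondary hydroxyl of a secondary–tertiary 1,2-diol to the α-hydroxy ketone; IBX is chosen because it does not cleave glycols, and the step removes the undefined C1 centre.

Step 18
Reactants: 26 silyl ether ketol
Product: 27 8,10-dihydroxy-1-ketone (4R,5S,6S,7R,8S,10R,11R)
Conditions: HF·pyridine, pyridine, THF, 0 → 20 °C
Reagents that add atoms: none
Why: Fluoride-mediated cleavage of the silyl ether with pyridine-buffered HF·pyridine, conditions that trisubstituted epoxides, lactones and the base-sensitive 13-acetoxymethyl group tolerate.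

Step 19
Reactants: 27 diol ketone
Product: 28 8-O-tigloyl-10-hydroxy-1-ketone (4R,5S,6S,7R,8S,10R,11R)
Conditions: (E)-2-methylbut-2-enoyl chloride, pyridine, DMAP (cat.), CH2Cl2, 0 → 20 °C
Reagents that add atoms: (E)-2-methylbut-2-enoyl chloride (tigloyl chloride), C/C=C(\C)C(Cl)=O
Why: Acylation with an acid chloride under nucleophilic catalysis; the secondary C8 hydroxyl reacts far faster than the tertiary C10 hydroxyl, tiglates do not isomerise under these conditions, and prompt acylation pre-empts migration of the lactone acyl group from O6 to O8.

Step 20
Reactants: 28 tiglate tertiary alcohol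
Product: 29 target, (4R,5S,6S,7R,8S,10R,11R)-10,13-diacetoxy-4,5-epoxy-1-oxo-8-tigloyloxygermacran-12,6-olide
Conditions: Ac2O, DMAP (1 equiv), Et3N, CH2Cl2, 20 → 35 °C
Reagents that add atoms: acetic anhydride, CC(=O)OC(C)=O
Why: 4-Dimethylaminopyridine-catalysed acetylation of a tertiary α-ketol hydroxyl; a full equivalent of catalyst and mild warming are planned, with the temperature kept low enough that acetic acid is not eliminated across C11–C13.

## Compound list

1 | nerol | CC(C)=CCC/C(C)=C\CO | starting material
2 | (2S,3R)-2,3-epoxynerol | OC[C@@H]1O[C@]1(C)CCC=C(C)C | intermediate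
3 | (2R,3R)-3-methyl-3-(4-methylpent-3-en-1-yl)oxirane-2-carbaldehyde | O=C[C@@H]1O[C@]1(C)CCC=C(C)C | intermediate
4 | ethynylmagnesium bromide | C#C[Mg]Br | starting material
5 | 3-chloro-2-methylprop-1-ene | C=C(C)CCl | starting material
6 | 2-methylpent-1-en-4-yne | C=C(C)CC#C | intermediate
7 | (E)-chloro(4-methylpenta-1,4-dien-1-yl)zirconocene | C=C(C)C/C=C/[Zr](Cl)(C1C=CC=C1)C1C=CC=C1 | intermediate (not isolated)
8 | (E)-methyl(4-methylpenta-1,4-dien-1-yl)zinc | C=C(C)C/C=C/[Zn]C | intermediate (not isolated)
9 | (1S,2E)-5-methyl-1-[(2S,3R)-3-methyl-3-(4-methylpent-3-en-1-yl)oxiran-2-yl]hexa-2,5-dien-1-ol (4R,5S,6S) | O[C@@H](/C=C/CC(C)=C)[C@@H]1O[C@]1(C)CCC=C(C)C | intermediate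
10 | ethyl vinyl ether | CCOC=C | starting material
11 | O6-(2-bromo-1-ethoxyethyl) ether of 9 (4R,5S,6S; C12 epimers) | CCOC(CBr)O[C@@H](/C=C/CC(C)=C)[C@@H]1O[C@]1(C)CCC=C(C)C | intermediate
12 | C8-[bis(dimethylglyoximato)(pyridine)cobalt] derivative of the cyclised 2-ethoxytetrahydrofuran (6,7-trans; C8 and C12 epimers) | CCOC1C[C@H]([CH-]CC(C)=C)[C@H](O1)[C@@H]1O[C@]1(C)CCC=C(C)C.CC(=NO)C(C)=N[O-].CC(=NO)C(C)=N[O-].c1ccncc1.[Co+3] | intermediate (not isolated)
13 | 2-ethoxytetrahydrofuran C8 O-(2,2,6,6-tetramethylpiperidin-1-yl) ether (4R,5S,6S,7S; 6,7-trans; C8 and C12 epimers) | CCOC1C[C@H](C(CC(C)=C)ON2C(C)(C)CCCC2(C)C)[C@H](O1)[C@@H]1O[C@]1(C)CCC=C(C)C | intermediate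
14 | C8 alcohol of the 2-ethoxytetrahydrofuran (4R,5S,6S,7R; C8 and C12 epimers) | CCOC1C[C@H](C(O)CC(C)=C)[C@H](O1)[C@@H]1O[C@]1(C)CCC=C(C)C | intermediate
15 | C8 ketone of the 2-ethoxytetrahydrofuran (4R,5S,6S,7S; C12 epimers) | CCOC1C[C@H](C(=O)CC(C)=C)[C@H](O1)[C@@H]1O[C@]1(C)CCC=C(C)C | intermediate
16 | (8S)-alcohol of the 2-ethoxytetrahydrofuran (4R,5S,6S,7R,8S; C12 epimers) | CCOC1C[C@H]([C@@H](O)CC(C)=C)[C@H](O1)[C@@H]1O[C@]1(C)CCC=C(C)C | intermediate
17 | (8S)-tert-butyldimethylsilyl ether of 16 (4R,5S,6S,7S,8S; C12 epimers) | CCOC1C[C@H]([C@@H](O[Si](C)(C)C(C)(C)C)CC(C)=C)[C@H](O1)[C@@H]1O[C@]1(C)CCC=C(C)C | intermediate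
18 | lactol from 17 (4R,5S,6S,7S,8S; C12 epimers) | OC1C[C@H]([C@@H](O[Si](C)(C)C(C)(C)C)CC(C)=C)[C@H](O1)[C@@H]1O[C@]1(C)CCC=C(C)C | intermediate
19 | γ-lactone with O8 silylated (4R,5S,6S,7S,8S) | O=C1C[C@H]([C@@H](O[Si](C)(C)C(C)(C)C)CC(C)=C)[C@H](O1)[C@@H]1O[C@]1(C)CCC=C(C)C | intermediate
20 | lithium enolate of lactone 19 | [Li]OC1=C[C@H]([C@@H](O[Si](C)(C)C(C)(C)C)CC(C)=C)[C@H](O1)[C@@H]1O[C@]1(C)CCC=C(C)C | intermediate (not isolated)
21 | (11R)-11-hydroxymethyl lactone (4R,5S,6S,7S,8S,11R) | O=C1[C@@H](CO)[C@H]([C@@H](O[Si](C)(C)C(C)(C)C)CC(C)=C)[C@H](O1)[C@@H]1O[C@]1(C)CCC=C(C)C | intermediate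
22 | 13-acetate of 21 (4R,5S,6S,7S,8S,11R) | O=C1[C@@H](COC(C)=O)[C@H]([C@@H](O[Si](C)(C)C(C)(C)C)CC(C)=C)[C@H](O1)[C@@H]1O[C@]1(C)CCC=C(C)C | intermediate
23 | bis(1,2,4-trioxolane) of 22 (ozonides of both olefins) | O=C1[C@@H](COC(C)=O)[C@H]([C@@H](O[Si](C)(C)C(C)(C)C)CC2(C)OOCO2)[C@H](O1)[C@@H]1O[C@]1(C)CCC1OOC(C)(C)O1 | intermediate (not isolated)
24 | keto aldehyde (C1 aldehyde, C10 methyl ketone; 4R,5S,6S,7S,8S,11R) | O=C1[C@@H](COC(C)=O)[C@H]([C@@H](O[Si](C)(C)C(C)(C)C)CC(C)=O)[C@H](O1)[C@@H]1O[C@]1(C)CCC=O | intermediate
25 | 13-acetoxy-4,5-epoxy-1,10-dihydroxy-8-silyloxygermacran-12,6-olide (4R,5S,6S,7S,8S,10R,11R; C1 epimers) | CC(C)(C)[Si](C)(C)O[C@H]1C[C@@](C)(O)C(O)CC[C@@]2(C)O[C@H]2[C@H]2OC(=O)[C@@H](COC(C)=O)[C@@H]21 | intermediate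
26 | 13-acetoxy-4,5-epoxy-10-hydroxy-1-oxo-8-silyloxygermacran-12,6-olide (4R,5S,6S,7S,8S,10R,11R) | CC(C)(C)[Si](C)(C)O[C@H]1C[C@@](C)(O)C(=O)CC[C@@]2(C)O[C@H]2[C@H]2OC(=O)[C@@H](COC(C)=O)[C@@H]21 | intermediate
27 | 13-acetoxy-4,5-epoxy-8,10-dihydroxy-1-oxogermacran-12,6-olide (4R,5S,6S,7R,8S,10R,11R) | O[C@H]1C[C@@](C)(O)C(=O)CC[C@@]2(C)O[C@H]2[C@H]2OC(=O)[C@@H](COC(C)=O)[C@@H]21 | intermediate
28 | 13-acetoxy-4,5-epoxy-10-hydroxy-1-oxo-8-tigloyloxygermacran-12,6-olide (4R,5S,6S,7R,8S,10R,11R) | C/C=C(\C)C(=O)O[C@H]1C[C@@](C)(O)C(=O)CC[C@@]2(C)O[C@H]2[C@H]2OC(=O)[C@@H](COC(C)=O)[C@@H]21 | intermediate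
29 | 10,13-diacetoxy-4,5-epoxy-1-oxo-8-tigloyloxygermacran-12,6-olide (4R,5S,6S,7R,8S,10R,11R) | C/C=C(\C)C(=O)O[C@H]1C[C@@](C)(OC(C)=O)C(=O)CC[C@@]2(C)O[C@H]2[C@H]2OC(=O)[C@@H](COC(C)=O)[C@@H]21 | target

## Step count and least certain steps

Total: 20 steps. Longest linear sequence: 19 steps (steps 1, 2 and 4–20 from nerol); step 3 is a one-step side branch.

**Step 6 (key step).** The most likely failure is loss of the secondary organocobalt intermediate by β-hydride elimination to an olefin before the nitroxide can capture the C8 radical; attack of the strongly nucleophilic monovalent cobalt on the epoxide is a second risk. Fallback: a tin hydride chain under air. From 11, Bu3SnH is added slowly in toluene at 0–20 °C while dry air is passed through the solution. The C11 radical cyclises as before and dioxygen intercepts the C8 radical to give the C8 hydroperoxide F1, which PPh3 reduces to alcohol 14, where the route is rejoined. This bypasses 13 and with it the acidic N–O cleavage of step 7, which is the other place where the epoxide and the acetal are exposed to acid.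

**Step 16.** The most likely failure is poor facial selectivity at C10, because its configuration depends on chain folding and not on a nearby stereocentre; simple reduction of the aldehyde and intermolecular coupling are further risks. Fallback: turn O8 into a directing group. From 24, HF·pyridine removes the silyl group to give hydroxy keto aldehyde F2. Under SmI2 the free hydroxyl and the C10 ketyl oxygen can bind the same trivalent samarium, and in such six-membered chelates the new bond is expected to form cis to the carbinol substituent, which here is the 8,10-syn arrangement; the product is triol F3. Regioselective oxidation of its 1,2-diol through the stannylene acetal (Bu2SnO, then N-bromosuccinimide) gives 27, where the route is rejoined. The price is a free O8 next to the lactone during the coupling.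

**Step 9.** The most likely failure is incomplete chelation by the weakly basic acetal oxygen, so that Felkin–Anh attack anti to C6 competes and gives the 8R alcohol. Fallback: inversion in place of direction. From 15, Li[BH(sBu)3] in THF at −78 °C is used to make the Felkin product on purpose, the (8R)-alcohol F4. Mitsunobu esterification (4-nitrobenzoic acid, PPh3, diisopropyl azodicarboxylate) inverts C8 to give the (8S)-4-nitrobenzoate F5, and K2CO3 in methanol releases 16.

**Step 4.** The most likely failure is poor 5,6-anti selectivity through partial chelation by zinc or zirconium, together with Lewis-acid-promoted opening of the epoxy aldehyde. Fallback: set C6 by reduction. From 9, taken as its C6 epimer mixture, Dess–Martin oxidation gives epoxy dienone F6. Zn(BH4)2 in Et2O at −30 °C, which reduces α,β-epoxy ketones through a five-membered chelate with anti selectivity, returns 9 as the (6S) alcohol.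

## Further compounds

F1 | step 6 | C8 hydroperoxide of the cyclised 2-ethoxytetrahydrofuran (6,7-trans; C8 and C12 epimers) | CCOC1C[C@H](C(OO)CC(C)=C)[C@H](O1)[C@@H]1O[C@]1(C)CCC=C(C)C
F2 | step 16 | keto aldehyde with free C8 hydroxyl (4R,5S,6S,7R,8S,11R) | O=C1[C@@H](COC(C)=O)[C@H]([C@@H](O)CC(C)=O)[C@H](O1)[C@@H]1O[C@]1(C)CCC=O
F3 | step 16 | 13-acetoxy-4,5-epoxy-1,8,10-trihydroxygermacran-12,6-olide (8S,10R; C1 epimers) | O[C@H]1C[C@@](C)(O)C(O)CC[C@@]2(C)O[C@H]2[C@H]2OC(=O)[C@@H](COC(C)=O)[C@@H]21
F4 | step 9 | (8R)-alcohol, C8 epimer of 16 (C12 epimers) | CCOC1C[C@H]([C@H](O)CC(C)=C)[C@H](O1)[C@@H]1O[C@]1(C)CCC=C(C)C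
F5 | step 9 | (8S)-4-nitrobenzoate of 16 (C12 epimers) | CCOC1C[C@H]([C@@H](OC(=O)c2ccc(cc2)[N+](=O)[O-])CC(C)=C)[C@H](O1)[C@@H]1O[C@]1(C)CCC=C(C)C
F6 | step 4 | (E)-5-methyl-1-[(2R,3R)-3-methyl-3-(4-methylpent-3-en-1-yl)oxiran-2-yl]hexa-2,5-dien-1-one | O=C(/C=C/CC(C)=C)[C@@H]1O[C@]1(C)CCC=C(C)C
A1 | alternative 1 | 1-[2-(4-methoxybenzyloxy)vinyl]-3-methyl-6-(prop-1-en-2-yl)cyclohex-2-en-1-ol (alkenyl groups trans; enol ether geometry left open) | COc1ccc(COC=C[C@]2(O)C=C(C)CC[C@H]2C(C)=C)cc1
A2 | alternative 1 | (Z,E)-cyclodeca-2,6-dienone with the C8 4-methoxybenzyl ether | COc1ccc(CO[C@H]2C/C(C)=C/CC/C(C)=C\C(=O)C2)cc1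
A3 | alternative 2 | 5-(tert-butyldimethylsilyloxymethyl)furan-2(5H)-one | O=C1C=C[C@@H](CO[Si](C)(C)C(C)(C)C)O1
A4 | alternative 2 | 2-[(2,2,4-trimethyl-1,3-dioxolan-4-yl)methyl]-1,3-dithiane | C[C@@]1(CC2SCCCS2)COC(C)(C)O1
A5 | alternative 2 | trans,trans-trisubstituted γ-lactone with C8 dithiane and C13 hydroxyl | C[C@@]1(CC2(SCCCS2)[C@H]2[C@H](CO)C(=O)O[C@@H]2CO[Si](C)(C)C(C)(C)C)COC(C)(C)O1
A6 | alternative 3 | eleven-membered sulfone (sulfur between C4 and C5) fused to the lactol methyl ether | CC(C)(C)[Si](C)(C)O[C@H]1C[C@@]2(C)OC(C)(C)O[C@H]2CCC(C)S(=O)(=O)C[C@H]2O[C@@H](OC)C[C@@H]21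
A7 | alternative 3 | Z-cyclodecene fused to the lactol methyl ether | CC(C)(C)[Si](C)(C)O[C@H]1C[C@@]2(C)OC(C)(C)O[C@H]2CC/C(C)=C\[C@H]2O[C@@H](OC)C[C@@H]21
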